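**Retrosynthetic overview**
- Last step: hydrogenolysis of the sixteen benzyl ethers of the fully protected tetramer.
- Each of the three interflavan C4–C8 bonds, together with the neighbouring C3–H bond, is made in one radical hydroarylation: a (2R)-2H-chromen-3-yl formate (enol formate of the flavan-3-one) plus the 8-bromide of the growing chain. Hydrogen-atom transfer sets C3 (2,3-cis) and nickel capture of the C4 radical sets C4 (3,4-trans). The chain grows from the catechin end, with re-bromination at C8 after each round.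
- Both monomers come from one (2R)-2H-chromene-3-carbaldehyde: Baeyer–Villiger oxidation gives the enol formate; decarbonylation, hydroboration and bromination give the 8-bromocatechin terminus.
- The chromene aldehyde comes from an organocatalytic oxa-Michael/aldol condensation of a salicylaldehyde (ring A, from resorcinol) with a cinnamaldehyde (ring B, from catechol and acrolein).
- Ring order: rings A and B are bought as aromatics; ring C of every unit is closed in the domino step and saturated later (hydroboration for the catechin unit, the radical step for the three epicatechin units).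

Assumption: the target is read as epicatechin-(4β→8)-epicatechin-(4β→8)-epicatechin-(4β→8)-catechin (upper units 2R,3R with the C4 bond trans to the C3 oxygen; terminal unit 2R,3S); α is the face of the C2 aryl group, β the opposite face.

Step 1
Reactants: 1 resorcinol
Product: 4 phloroglucinol, via bis(trimethylsilyl) ether 2 (not isolated), via arylboronic pinacol ester 3 (not isolated)
Conditions: HMDS, cat. TMSCl, 80 °C, evaporate; B2pin2, [Ir(OMe)(cod)]2 (1.5 mol %), dtbpy (3 mol %), hexane, 80 °C; then Oxone (2KHSO5·KHSO4·K2SO4), acetone/H2O, rt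
Reagents that add atoms: Oxone, active salt KHSO5, [K+].[O-]S(=O)(=O)OO (new phenol oxygen of 4); hexamethyldisilazane, C[Si](C)(C)N[Si](C)(C)C (silyl groups of 2 and 3 only); bis(pinacolato)diboron, CC1(C)OB(OC1(C)C)B1OC(C)(C)C(C)(C)O1 (boryl group of 3 only)
Why: The silylated diol undergoes sterically controlled iridium-catalysed C–H borylation at C5, the only C–H with no ortho substituent, and Oxone then oxidises the C–B bond and hydrolyses the silyl ethers (one-pot C–H borylation/oxidation to a meta-substituted phenol).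

Step 2
Reactants: 4 phloroglucinol
Product: 6 2,4,6-trihydroxybenzaldehyde, via iminium chloride 5 (not isolated)
Conditions: POCl3, DMF, EtOAc, 0 °C to rt; then H2O, 50 °C
Reagents that add atoms: N,N-dimethylformamide, CN(C)C=O (formyl carbon); water, O (carbonyl oxygen); phosphoryl chloride, O=P(Cl)(Cl)Cl (chloride of 5 only)
Why: Vilsmeier–Haack formylation of the very electron-rich ring stops after one formyl group because the iminium salt deactivates the ring, and hydrolysis releases the aldehyde.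

Step 3
Reactants: 6 2,4,6-trihydroxybenzaldehyde
Product: 7 4,6-bis(benzyloxy)-2-hydroxybenzaldehyde
Conditions: BnBr (2.05 equiv), K2CO3 (2.1 equiv), DMF, 0 °C to rt
Reagents that add atoms: benzyl bromide, BrCc1ccccc1
Why: Williamson etherification takes the para hydroxyl and one ortho hydroxyl, while the remaining ortho hydroxyl is hydrogen-bonded to the aldehyde and stays free.

Step 4
Reactants: 8 catechol
Product: 9 1,2-bis(benzyloxy)benzene
Conditions: BnBr (2.2 equiv), K2CO3, DMF, 60 °C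
Reagents that add atoms: benzyl bromide, BrCc1ccccc1
Why: Double Williamson ether synthesis protects both phenols as hydrogenolysable benzyl ethers.

Step 5
Reactants: 9 1,2-bis(benzyloxy)benzene
Product: 10 1,2-bis(benzyloxy)-4-iodobenzene
Conditions: NIS, cat. CF3CO2H, MeCN, rt
Reagents that add atoms: N-iodosuccinimide, O=C1CCC(=O)N1I
Why: Electrophilic aromatic iodination goes para to an alkoxy group on the dialkoxy ring, which is far more activated than the benzyl phenyl rings.

Step 6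
Reactants: 10 1,2-bis(benzyloxy)-4-iodobenzene; 11 acrolein
Product: 12 (E)-3-[3,4-bis(benzyloxy)phenyl]prop-2-enal
Conditions: Pd(OAc)2 (3 mol %), n-Bu4NCl, NaHCO3, DMF, 50 °C
Reagents that add atoms: none
Why: Mizoroki–Heck arylation of acrolein under Jeffery conditions gives the E-cinnamaldehyde by syn insertion and syn β-hydride elimination.

Step 7
Reactants: 7 4,6-bis(benzyloxy)-2-hydroxybenzaldehyde; 12 (E)-3-[3,4-bis(benzyloxy)phenyl]prop-2-enal
Product: 13 (2R)-5,7-bis(benzyloxy)-2-[3,4-bis(benzyloxy)phenyl]-2H-chromene-3-carbaldehyde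
Conditions: (S)-α,α-diphenylprolinol trimethylsilyl ether (20 mol %), 2-nitrobenzoic acid (20 mol %), 4 Å MS, toluene, rt
Reagents that add atoms: none
Why: In this organocatalytic domino oxa-Michael/aldol condensation the iminium ion of 12 is attacked by the phenol of 7 on the Si face of the β-carbon (the Re face is shielded by the CPh2OSiMe3 group of the S catalyst), and the enamine then closes onto the aryl aldehyde and dehydrates, which forms ring C and sets C2 as R.

Step 8
Reactants: 13 (2R)-5,7-bis(benzyloxy)-2-[3,4-bis(benzyloxy)phenyl]-2H-chromene-3-carbaldehyde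
Product: 14 (2R)-5,7-bis(benzyloxy)-2-[3,4-bis(benzyloxy)phenyl]-2H-chromen-3-yl formate
Conditions: mCPBA (1.1 equiv), NaHCO3, CH2Cl2, 0 °C
Reagents that add atoms: 3-chloroperoxybenzoic acid, OOC(=O)c1cccc(Cl)c1
Why: Baeyer–Villiger (Dakin-type) oxidation of the electron-rich enal, with migration of the alkenyl group in preference to hydrogen, turns the formyl group into the enol formate with fixed C3=C4 regiochemistry and leaves C2 untouched.

Step 9
Reactants: 13 (2R)-5,7-bis(benzyloxy)-2-[3,4-bis(benzyloxy)phenyl]-2H-chromene-3-carbaldehyde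
Product: 15 (2S)-5,7-bis(benzyloxy)-2-[3,4-bis(benzyloxy)phenyl]-2H-chromene
Conditions: RhCl(PPh3)3 (1.05 equiv), toluene, 100 °C
Reagents that add atoms: none
Why: Tsuji–Wilkinson decarbonylation (aldehyde C–H oxidative addition, CO extrusion, reductive elimination) removes the formyl carbon and keeps the alkene and the C2 centre, whose descriptor changes to S only through the CIP priorities.

Step 10
Reactants: 15 (2S)-5,7-bis(benzyloxy)-2-[3,4-bis(benzyloxy)phenyl]-2H-chromene
Product: 17 5,7,3',4'-tetra-O-benzyl-(+)-catechin, via C3 alkylborane 16 (not isolated)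
Conditions: BH3·THF, THF, 0 °C to rt; then NaOH, H2O2, 0 °C
Reagents that add atoms: hydrogen peroxide, OO (hydroxyl oxygen of 17); borane–tetrahydrofuran, [BH3-][O+]1CCCC1 (boron of 16 only)
Why: In this hydroboration–oxidation boron adds to C3 (β to the electron-rich arene) from the face opposite the C2 aryl group and is replaced by OH with retention, which sets the 2,3-trans (3S) centre of the catechin unit.

Step 11
Reactants: 17 5,7,3',4'-tetra-O-benzyl-(+)-catechin
Product: 18 8-bromo-5,7,3',4'-tetra-O-benzyl-(+)-catechin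
Conditions: NBS (1.0 equiv), CH2Cl2, −40 to 0 °C
Reagents that add atoms: N-bromosuccinimide, O=C1CCC(=O)N1Br
Why: Electrophilic aromatic bromination of the phloroglucinol-type ring A is selective for C8 at low temperature, as is established for protected catechins.

Step 12
Reactants: 14 (2R)-5,7-bis(benzyloxy)-2-[3,4-bis(benzyloxy)phenyl]-2H-chromen-3-yl formate (1.5 equiv); 18 8-bromo-5,7,3',4'-tetra-O-benzyl-(+)-catechin
Product: 20 5,7,3',4'-tetra-O-benzylepicatechin-(4β→8)-5,7,3',4'-tetra-O-benzylcatechin, via dimer formate 19 (not isolated)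
Conditions: Fe(dpm)3 [iron tris(2,2,6,6-tetramethylheptane-3,5-dionate)] (25 mol %), NiBr2·diglyme (10 mol %), dtbbpy (12 mol %), PhSiH2(Oi-Pr) (2.5 equiv), Mn powder (0.2 equiv), DCE/DMPU, 35 °C; then K2CO3, MeOH, 0 °C
Reagents that add atoms: none
Why: Proposed new method: an iron hydride formed from Fe(dpm)3 and the silane transfers a hydrogen atom to C3 of the styrene-like enol formate 14 on the face opposite the pseudo-axial C2 aryl group (this sets the 2,3-cis centre and gives the C4 benzylic radical, which is better stabilised than the alternative α-formyloxy radical), the radical is captured on its open β face by the aryl–nickel species from 18 and reductive elimination gives the 3,4-trans 4β→8 bond, after which mild methanolysis removes the formate; the closest known reaction type is the iron/nickel dual-catalysed Mukaiyama-type (MHAT) Markovnikov hydroarylation of olefins with aryl halides.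

Step 13
Reactants: 20 5,7,3',4'-tetra-O-benzylepicatechin-(4β→8)-5,7,3',4'-tetra-O-benzylcatechin
Product: 21 8-bromo-5,7,3',4'-tetra-O-benzylepicatechin-(4β→8)-5,7,3',4'-tetra-O-benzylcatechin
Conditions: NBS (1.0 equiv), CH2Cl2, −78 to −20 °C
Reagents that add atoms: N-bromosuccinimide, O=C1CCC(=O)N1Br
Why: Electrophilic aromatic bromination takes the only free C8 (upper unit, between the ring oxygen and one benzyloxy group), while the C6 positions between two benzyloxy groups react more slowly, as in the monomer.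

Step 14
Reactants: 14 (2R)-5,7-bis(benzyloxy)-2-[3,4-bis(benzyloxy)phenyl]-2H-chromen-3-yl formate (1.5 equiv); 21 8-bromo-5,7,3',4'-tetra-O-benzylepicatechin-(4β→8)-5,7,3',4'-tetra-O-benzylcatechin
Product: 23 dodeca-O-benzyl-epicatechin-(4β→8)-epicatechin-(4β→8)-catechin, via trimer formate 22 (not isolated)
Conditions: Fe(dpm)3 (25 mol %), NiBr2·diglyme (10 mol %), dtbbpy (12 mol %), PhSiH2(Oi-Pr) (2.5 equiv), Mn powder (0.2 equiv), DCE/DMPU, 35 °C; then K2CO3, MeOH, 0 °C
Reagents that add atoms: none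
Why: Proposed new method: as in step 12, hydrogen-atom transfer from the iron hydride to C3 of 14 anti to the C2 aryl group gives the 2,3-cis C4 benzylic radical, which the aryl–nickel species from 21 captures on the β face to give the 3,4-trans 4β→8 bond before methanolysis of the formate; the closest known reaction type is the iron/nickel dual-catalysed MHAT hydroarylation of olefins with aryl halides.

Step 15
Reactants: 23 dodeca-O-benzyl-epicatechin-(4β→8)-epicatechin-(4β→8)-catechin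
Product: 24 8-bromo-dodeca-O-benzyl-epicatechin-(4β→8)-epicatechin-(4β→8)-catechin
Conditions: NBS (1.0 equiv), CH2Cl2, −78 to −20 °C
Reagents that add atoms: N-bromosuccinimide, O=C1CCC(=O)N1Br
Why: Electrophilic aromatic bromination again takes the single free C8 of the uppermost unit in preference to the three more hindered C6 positions.

Step 16
Reactants: 14 (2R)-5,7-bis(benzyloxy)-2-[3,4-bis(benzyloxy)phenyl]-2H-chromen-3-yl formate (1.5 equiv); 24 8-bromo-dodeca-O-benzyl-epicatechin-(4β→8)-epicatechin-(4β→8)-catechin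
Product: 26 hexadeca-O-benzyl-epicatechin-(4β→8)-epicatechin-(4β→8)-epicatechin-(4β→8)-catechin, via tetramer formate 25 (not isolated)
Conditions: Fe(dpm)3 (25 mol %), NiBr2·diglyme (10 mol %), dtbbpy (12 mol %), PhSiH2(Oi-Pr) (2.5 equiv), Mn powder (0.2 equiv), DCE/DMPU, 35 °C; then K2CO3, MeOH, 0 °C
Reagents that add atoms: none
Why: Proposed new method: as in step 12, hydrogen-atom transfer to C3 of 14 anti to the C2 aryl group and β-face capture of the C4 benzylic radical by the aryl–nickel species from 24 set the last 2,3-cis-3,4-trans unit and the third 4β→8 bond before methanolysis of the formate; the closest known reaction type is the iron/nickel dual-catalysed MHAT hydroarylation of olefins with aryl halides.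

Step 17
Reactants: 26 hexadeca-O-benzyl-epicatechin-(4β→8)-epicatechin-(4β→8)-epicatechin-(4β→8)-catechin
Product: 27 epicatechin-(4β→8)-epicatechin-(4β→8)-epicatechin-(4β→8)-catechin (the target tetramer)
Conditions: H2 (1 atm), Pd(OH)2/C, THF/MeOH/H2O, rt
Reagents that add atoms: none
Why: Hydrogenolysis of the sixteen benzyl ethers over Pd(OH)2/C is neutral, so the acid-sensitive interflavan bonds and all twelve stereocentres are left untouched.

**Compound list**
1 | resorcinol (benzene-1,3-diol) | Oc1cccc(O)c1 | starting material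
2 | 1,3-bis(trimethylsilyloxy)benzene | C[Si](C)(C)Oc1cccc(O[Si](C)(C)C)c1 | intermediate
3 | 2-[3,5-bis(trimethylsilyloxy)phenyl]-4,4,5,5-tetramethyl-1,3,2-dioxaborolane | C[Si](C)(C)Oc1cc(O[Si](C)(C)C)cc(c1)B1OC(C)(C)C(C)(C)O1 | intermediate
4 | phloroglucinol (benzene-1,3,5-triol) | Oc1cc(O)cc(O)c1 | intermediate
5 | N,N-dimethyl-(2,4,6-trihydroxyphenyl)methaniminium chloride | C[N+](C)=Cc1c(O)cc(O)cc1O.[Cl-] | intermediate
6 | 2,4,6-trihydroxybenzaldehyde | O=Cc1c(O)cc(O)cc1O | intermediate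
7 | 4,6-bis(benzyloxy)-2-hydroxybenzaldehyde | O=Cc1c(O)cc(OCc2ccccc2)cc1OCc1ccccc1 | intermediate
8 | catechol (benzene-1,2-diol) | Oc1ccccc1O | starting material
9 | 1,2-bis(benzyloxy)benzene | C(Oc1ccccc1OCc1ccccc1)c1ccccc1 | intermediate
10 | 1,2-bis(benzyloxy)-4-iodobenzene | Ic1ccc(OCc2ccccc2)c(OCc2ccccc2)c1 | intermediate
11 | acrolein (prop-2-enal) | C=CC=O | starting material
12 | (E)-3-[3,4-bis(benzyloxy)phenyl]prop-2-enal | O=C/C=C/c1ccc(OCc2ccccc2)c(OCc2ccccc2)c1 | intermediate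
13 | (2R)-5,7-bis(benzyloxy)-2-[3,4-bis(benzyloxy)phenyl]-2H-chromene-3-carbaldehyde | O(Cc1ccccc1)c1cc(OCc3ccccc3)c2c(c1)O[C@H](c1ccc(OCc3ccccc3)c(OCc3ccccc3)c1)C(C=O)=C2 | intermediate
14 | (2R)-5,7-bis(benzyloxy)-2-[3,4-bis(benzyloxy)phenyl]-2H-chromen-3-yl formate | O(Cc1ccccc1)c1cc(OCc3ccccc3)c2c(c1)O[C@H](c1ccc(OCc3ccccc3)c(OCc3ccccc3)c1)C(OC=O)=C2 | intermediate
15 | (2S)-5,7-bis(benzyloxy)-2-[3,4-bis(benzyloxy)phenyl]-2H-chromene (same spatial arrangement at C2 as in 13) | O(Cc1ccccc1)c1cc(OCc3ccccc3)c2c(c1)O[C@H](c1ccc(OCc3ccccc3)c(OCc3ccccc3)c1)C=C2 | intermediate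
16 | [(2S,3S)-5,7-bis(benzyloxy)-2-[3,4-bis(benzyloxy)phenyl]chroman-3-yl]borane, boron trans to the C2 aryl group (shown as the monoalkylborane; spatial arrangement as in 17) | O(Cc1ccccc1)c1cc(OCc3ccccc3)c2c(c1)O[C@H](c1ccc(OCc3ccccc3)c(OCc3ccccc3)c1)[C@@H](B)C2 | intermediate
17 | 5,7,3',4'-tetra-O-benzyl-(+)-catechin, (2R,3S)-5,7-bis(benzyloxy)-2-[3,4-bis(benzyloxy)phenyl]chroman-3-ol | O(Cc1ccccc1)c1cc(OCc3ccccc3)c2c(c1)O[C@H](c1ccc(OCc3ccccc3)c(OCc3ccccc3)c1)[C@@H](O)C2 | intermediate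
18 | 8-bromo-5,7,3',4'-tetra-O-benzyl-(+)-catechin, (2R,3S) | O(Cc1ccccc1)c1cc(OCc3ccccc3)c2c(c1Br)O[C@H](c1ccc(OCc3ccccc3)c(OCc3ccccc3)c1)[C@@H](O)C2 | intermediate
19 | 3-O-formyl-5,7,3',4'-tetra-O-benzylepicatechin-(4β→8)-5,7,3',4'-tetra-O-benzylcatechin (upper unit 2R,3R with the C4–C8 bond trans to the C3 oxygen and the C2 aryl; lower unit 2R,3S) | O(Cc1ccccc1)c1cc(OCc3ccccc3)c2c(c1)O[C@H](c1ccc(OCc3ccccc3)c(OCc3ccccc3)c1)[C@H](OC=O)[C@H]2c1c(OCc3ccccc3)cc(OCc3ccccc3)c2c1O[C@H](c1ccc(OCc3ccccc3)c(OCc3ccccc3)c1)[C@@H](O)C2 | intermediate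
20 | 5,7,3',4'-tetra-O-benzylepicatechin-(4β→8)-5,7,3',4'-tetra-O-benzylcatechin (the octa-O-benzyl dimer; stereochemistry as in 19) | O(Cc1ccccc1)c1cc(OCc3ccccc3)c2c(c1)O[C@H](c1ccc(OCc3ccccc3)c(OCc3ccccc3)c1)[C@H](O)[C@H]2c1c(OCc3ccccc3)cc(OCc3ccccc3)c2c1O[C@H](c1ccc(OCc3ccccc3)c(OCc3ccccc3)c1)[C@@H](O)C2 | intermediate
21 | 20 carrying bromine at C8 of the upper (epicatechin) unit | O(Cc1ccccc1)c1cc(OCc3ccccc3)c2c(c1Br)O[C@H](c1ccc(OCc3ccccc3)c(OCc3ccccc3)c1)[C@H](O)[C@H]2c1c(OCc3ccccc3)cc(OCc3ccccc3)c2c1O[C@H](c1ccc(OCc3ccccc3)c(OCc3ccccc3)c1)[C@@H](O)C2 | intermediate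
22 | dodeca-O-benzyl-epicatechin-(4β→8)-epicatechin-(4β→8)-catechin with a 3-O-formyl group on the uppermost unit (both upper units 2R,3R, 4β; terminal unit 2R,3S) | O(Cc1ccccc1)c1cc(OCc3ccccc3)c2c(c1)O[C@H](c1ccc(OCc3ccccc3)c(OCc3ccccc3)c1)[C@H](OC=O)[C@H]2c1c(OCc3ccccc3)cc(OCc3ccccc3)c2c1O[C@H](c1ccc(OCc3ccccc3)c(OCc3ccccc3)c1)[C@H](O)[C@H]2c1c(OCc3ccccc3)cc(OCc3ccccc3)c2c1O[C@H](c1ccc(OCc3ccccc3)c(OCc3ccccc3)c1)[C@@H](O)C2 | intermediate
23 | dodeca-O-benzyl-epicatechin-(4β→8)-epicatechin-(4β→8)-catechin (the protected trimer; stereochemistry as in 22) | O(Cc1ccccc1)c1cc(OCc3ccccc3)c2c(c1)O[C@H](c1ccc(OCc3ccccc3)c(OCc3ccccc3)c1)[C@H](O)[C@H]2c1c(OCc3ccccc3)cc(OCc3ccccc3)c2c1O[C@H](c1ccc(OCc3ccccc3)c(OCc3ccccc3)c1)[C@H](O)[C@H]2c1c(OCc3ccccc3)cc(OCc3ccccc3)c2c1O[C@H](c1ccc(OCc3ccccc3)c(OCc3ccccc3)c1)[C@@H](O)C2 | intermediate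
24 | 23 carrying bromine at C8 of the uppermost unit | O(Cc1ccccc1)c1cc(OCc3ccccc3)c2c(c1Br)O[C@H](c1ccc(OCc3ccccc3)c(OCc3ccccc3)c1)[C@H](O)[C@H]2c1c(OCc3ccccc3)cc(OCc3ccccc3)c2c1O[C@H](c1ccc(OCc3ccccc3)c(OCc3ccccc3)c1)[C@H](O)[C@H]2c1c(OCc3ccccc3)cc(OCc3ccccc3)c2c1O[C@H](c1ccc(OCc3ccccc3)c(OCc3ccccc3)c1)[C@@H](O)C2 | intermediate
25 | hexadeca-O-benzyl-epicatechin-(4β→8)-epicatechin-(4β→8)-epicatechin-(4β→8)-catechin with a 3-O-formyl group on the uppermost unit (three upper units 2R,3R, 4β; terminal unit 2R,3S) | O(Cc1ccccc1)c1cc(OCc3ccccc3)c2c(c1)O[C@H](c1ccc(OCc3ccccc3)c(OCc3ccccc3)c1)[C@H](OC=O)[C@H]2c1c(OCc3ccccc3)cc(OCc3ccccc3)c2c1O[C@H](c1ccc(OCc3ccccc3)c(OCc3ccccc3)c1)[C@H](O)[C@H]2c1c(OCc3ccccc3)cc(OCc3ccccc3)c2c1O[C@H](c1ccc(OCc3ccccc3)c(OCc3ccccc3)c1)[C@H](O)[C@H]2c1c(OCc3ccccc3)cc(OCc3ccccc3)c2c1O[C@H](c1ccc(OCc3ccccc3)c(OCc3ccccc3)c1)[C@@H](O)C2 | intermediate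
26 | hexadeca-O-benzyl-epicatechin-(4β→8)-epicatechin-(4β→8)-epicatechin-(4β→8)-catechin (all phenols benzylated, four free C3 hydroxyls; stereochemistry as in 25) | O(Cc1ccccc1)c1cc(OCc3ccccc3)c2c(c1)O[C@H](c1ccc(OCc3ccccc3)c(OCc3ccccc3)c1)[C@H](O)[C@H]2c1c(OCc3ccccc3)cc(OCc3ccccc3)c2c1O[C@H](c1ccc(OCc3ccccc3)c(OCc3ccccc3)c1)[C@H](O)[C@H]2c1c(OCc3ccccc3)cc(OCc3ccccc3)c2c1O[C@H](c1ccc(OCc3ccccc3)c(OCc3ccccc3)c1)[C@H](O)[C@H]2c1c(OCc3ccccc3)cc(OCc3ccccc3)c2c1O[C@H](c1ccc(OCc3ccccc3)c(OCc3ccccc3)c1)[C@@H](O)C2 | intermediate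
27 | epicatechin-(4β→8)-epicatechin-(4β→8)-epicatechin-(4β→8)-catechin (the target tetramer) | Oc1cc(O)c2c(c1)O[C@H](c1ccc(O)c(O)c1)[C@H](O)[C@H]2c1c(O)cc(O)c2c1O[C@H](c1ccc(O)c(O)c1)[C@H](O)[C@H]2c1c(O)cc(O)c2c1O[C@H](c1ccc(O)c(O)c1)[C@H](O)[C@H]2c1c(O)cc(O)c2c1O[C@H](c1ccc(O)c(O)c1)[C@@H](O)C2 | target

**Totals**
Total step count: 17. Longest linear sequence: 13 steps (steps 1, 2, 3, 7, 9, 10, 11, 12, 13, 14, 15, 16, 17).

**Steps most likely to fail**

Step 12 (the same reaction returns in steps 14 and 16). Two things are untested: whether the hydrogen atom goes to C3 rather than C4 of the enol formate, and whether a hindered benzylic radical couples with a di-ortho-substituted, electron-rich aryl–nickel species. The fallback sets out from 14 and rejoins the route at 19. Hydrogenation of 14 with [Ir(cod)(PCy3)(py)]PF6 and H2 in CH2Cl2 adds hydrogen anti to the C2 aryl group and gives 3-O-formyl-5,7,3',4'-tetra-O-benzylepicatechin F1. DDQ with 2-ethoxyethanol in CH2Cl2 oxidises C4 of F1 and gives the 4β-(2-ethoxyethoxy) ether F2. Catalytic TMSOTf at −78 °C ionises F2, and the C4 cation is trapped on its β face at C8 by an excess of 17 (4 equiv) to give 19; methanolysis as in step 12 then gives 20. In the later rounds 20 and 23 take the place of 17 and the route is rejoined at 22 and 25.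

Step 7. The salicylaldehyde is electron-rich and flanked by a benzyloxy group, so the aldol closure may be slow, and a reversible oxa-Michael step could erode the enantiomeric excess. The fallback sets out from 7 and 12 and rejoins at 13. Heating 7 and 12 with K2CO3 in dioxane at 100 °C (phenoxide oxa-Michael addition and aldol condensation, no amine) gives the racemic chromene aldehyde F3. F3 is resolved by preparative chromatography on a chiral stationary phase (supercritical CO2/MeOH), and the (2R) enantiomer is 13.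

Step 15. The trimer offers three C6 positions besides the one wanted C8, so mono-bromination may not be clean (step 13 poses the same question with fewer competing sites). The fallback sets out from 13, 14 and 21 and rejoins at 26, so that no trimer is brominated. NBS on 13 gives the 8-bromo aldehyde F4. The hydroarylation of step 12 between 14 and F4 (aqueous NaHCO3 work-up, no methanolysis) gives the dimeric aldehyde F5. mCPBA as in step 8 converts F5 into the dimeric enol formate F6. Hydroarylation of F6 with 21 gives the tetramer bis-formate F7, and K2CO3/MeOH in the same flask gives 26; steps 14 to 16 are bypassed.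

**Further compounds**
F1 | step 12 | 3-O-formyl-5,7,3',4'-tetra-O-benzylepicatechin, (2R,3R) | O(Cc1ccccc1)c1cc(OCc3ccccc3)c2c(c1)O[C@H](c1ccc(OCc3ccccc3)c(OCc3ccccc3)c1)[C@H](OC=O)C2
F2 | step 12 | 3-O-formyl-4β-(2-ethoxyethoxy)-5,7,3',4'-tetra-O-benzylepicatechin (2,3-cis, 3,4-trans) | O(Cc1ccccc1)c1cc(OCc3ccccc3)c2c(c1)O[C@H](c1ccc(OCc3ccccc3)c(OCc3ccccc3)c1)[C@H](OC=O)[C@H]2OCCOCC
F3 | step 7 | racemic 5,7-bis(benzyloxy)-2-[3,4-bis(benzyloxy)phenyl]-2H-chromene-3-carbaldehyde | O(Cc1ccccc1)c1cc(OCc3ccccc3)c2c(c1)OC(c1ccc(OCc3ccccc3)c(OCc3ccccc3)c1)C(C=O)=C2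
F4 | step 15 | (2R)-8-bromo-5,7-bis(benzyloxy)-2-[3,4-bis(benzyloxy)phenyl]-2H-chromene-3-carbaldehyde | O(Cc1ccccc1)c1cc(OCc3ccccc3)c2c(c1Br)O[C@H](c1ccc(OCc3ccccc3)c(OCc3ccccc3)c1)C(C=O)=C2
F5 | step 15 | 3-O-formyl-5,7,3',4'-tetra-O-benzylepicatechin joined 4β→8 to (2R)-5,7-bis(benzyloxy)-2-[3,4-bis(benzyloxy)phenyl]-2H-chromene-3-carbaldehyde | O(Cc1ccccc1)c1cc(OCc3ccccc3)c2c(c1)O[C@H](c1ccc(OCc3ccccc3)c(OCc3ccccc3)c1)[C@H](OC=O)[C@H]2c1c(OCc3ccccc3)cc(OCc3ccccc3)c2c1O[C@H](c1ccc(OCc3ccccc3)c(OCc3ccccc3)c1)C(C=O)=C2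
F6 | step 15 | 3-O-formyl-5,7,3',4'-tetra-O-benzylepicatechin joined 4β→8 to (2R)-5,7-bis(benzyloxy)-2-[3,4-bis(benzyloxy)phenyl]-2H-chromen-3-yl formate | O(Cc1ccccc1)c1cc(OCc3ccccc3)c2c(c1)O[C@H](c1ccc(OCc3ccccc3)c(OCc3ccccc3)c1)[C@H](OC=O)[C@H]2c1c(OCc3ccccc3)cc(OCc3ccccc3)c2c1O[C@H](c1ccc(OCc3ccccc3)c(OCc3ccccc3)c1)C(OC=O)=C2
F7 | step 15 | hexadeca-O-benzyl-epicatechin-(4β→8)-epicatechin-(4β→8)-epicatechin-(4β→8)-catechin with 3-O-formyl groups on the two uppermost units | O(Cc1ccccc1)c1cc(OCc3ccccc3)c2c(c1)O[C@H](c1ccc(OCc3ccccc3)c(OCc3ccccc3)c1)[C@H](OC=O)[C@H]2c1c(OCc3ccccc3)cc(OCc3ccccc3)c2c1O[C@H](c1ccc(OCc3ccccc3)c(OCc3ccccc3)c1)[C@H](OC=O)[C@H]2c1c(OCc3ccccc3)cc(OCc3ccccc3)c2c1O[C@H](c1ccc(OCc3ccccc3)c(OCc3ccccc3)c1)[C@H](O)[C@H]2c1c(OCc3ccccc3)cc(OCc3ccccc3)c2c1O[C@H](c1ccc(OCc3ccccc3)c(OCc3ccccc3)c1)[C@@H](O)C2
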